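Start from 0.800 equiv of reagent: one reagent goes into each product, so the charge allows 80.0 % of the substrate charged, and reagent is the limiting reagent. The last readings of midnight, dawn and summer stand at 79.1 %, 80.0 % and 79.8 %.

| flask | substrate | reagent | catalyst | temperature | remark | time |
|---|---|---|---|---|---|---|
| midnight | 20 mM | 0.80 equiv | 1.4 mol% | 45 °C | run made earlier |  |
| dawn | 20 mM | 0.80 equiv | 2.2 mol% | 65 °C | run made earlier |  |
| summer | 30 mM | 0.80 equiv | 1 mol% | 45 °C | run made earlier |  |
| blue | 20 mM | 0.800 equiv | 1 mol% | 80 °C |  | 25 h |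
| grey | 20 mM | 0.800 equiv | 1 mol% | 50 °C |  | 25 h |

| run | time / h | product / % | substrate / % |
|---|---|---|---|
| midnight | 6.00 | 66.8 | 32.5 |
| midnight | 15.0 | 77.3 | 21.6 |
| midnight | 30.0 | 79.8 | 20.4 |
| midnight | 50.0 | 79.9 | 20.7 |
| midnight | 72.0 | 81.0 | 20.1 |
| midnight | 96.0 | 80.2 | 20.0 |
| midnight | 120 | 79.1 | 20.6 |
| dawn | 3.00 | 75.7 | 24.5 |
| dawn | 5.00 | 79.0 | 21.1 |
| dawn | 8.00 | 80.1 | 20.1 |
| dawn | 12.0 | 79.4 | 19.6 |
| dawn | 15.0 | 79.6 | 20.1 |
| dawn | 25.0 | 80.1 | 19.4 |
| dawn | 40.0 | 80.0 | 19.3 |
| summer | 8.00 | 75.5 | 23.4 |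
| summer | 15.0 | 79.0 | 21.7 |
| summer | 30.0 | 81.0 | 20.0 |
| summer | 60.0 | 80.3 | 19.6 |
| summer | 120 | 79.8 | 19.6 |

(standard deviation of a reading: 0.5 percentage points)

1. the best flask by amount of product, in percent of the substrate charged; "all alike" if 1.5 percentage points covers them all (blue / grey / all alike)
2. amount of product at the end, in percent of the substrate charged, blue
3. amount of product at the end, in percent of the substrate charged, grey

- steps thought possible: substrate + reagent + catalyst -> product + catalyst

So ask how close to that ceiling blue and grey come in 25 h. Take the rate as k × substrate × reagent × catalyst. Substrate minus reagent, the surplus, stays constant, and the rate law integrates to a straight line: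

    ln(share of substrate left / share of reagent left) = time / lifetime
    lifetime = reciprocal of (k × catalyst × surplus)

Once substrate stands near the surplus, reagent decays pseudo-first-order with this lifetime. Read k from the first reading of each run, shares taken from product:

    midnight, 45 °C: k = 1.04 × 10⁵ M⁻² h⁻¹
    summer, 45 °C: k = 1.02 × 10⁵ M⁻² h⁻¹
    dawn, 65 °C: k = 2.86 × 10⁵ M⁻² h⁻¹

Midnight and summer differ in substrate and loading, yet their readings match. Dawn against midnight reads an activation energy of 45.2 kJ mol⁻¹. Carry k to each flask and count lifetimes; my own reckoning gives: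

    blue: reagent lifetime 2.21 h, 11.3 lifetimes, product 80.0 %
    grey: reagent lifetime 9.22 h, 2.71 lifetimes, product 78.9 %

In this reckoning blue leads grey by 1.1 percentage points, less than the margin of 1.5 points, so call them alike.

The forecast says all alike: blue 80 % (78.5 % to 81 %), “barring unseen catalyst or product loss”, and grey 78.9 % (77.5 % to 79.8 %).

The simulation gives all alike: blue 80.0 %, grey 79.2 %, with catalyst in blue at 100 % after 25.0 h.

substrate + reagent + catalyst → product + catalyst, rate k1*[substrate]*[reagent]*[catalyst]/(1 + ([substrate]/sat1)) (37.6 mM, k = 1.74 × 10⁵ M⁻² h⁻¹, Ea = 42.0 kJ mol⁻¹); (constants at 50 °C) At 12.5 h blue has had 5.66 lifetimes, which leave 0.0701 % of the reagent, and blue holds 0.0620 %. Now take the neighbour, blue with 5.0 mM of substrate and the same equivalents and loading. Catalyst and surplus both shrink with substrate, so the lifetime grows to 35.4 h. That is 0.706 lifetimes, which leaves 16.3 % of the reagent and gives product 67.0 %. The neighbour holds 15 % of its reagent and 68.2 % product.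

The runs were generated by integration with made-up constants; scatter was added.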